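The earlier runs and the new flask were computed for an exercise, and the scatter is random.

Late in Sunday's run, at 10.0 min, open intermediate is down to 2% and target to 5%. You want to know how Monday's flask, with less reagent, runs up to that time.

the same everywhere: substrate 40 mM

| flask | partner | reagent | remark | time |
|---|---|---|---|---|
| Monday's | 40 mM | 80 mM | the very flask that is asked about, followed so far |  |
| Sunday's | 40 mM | 120 mM | run made earlier |  |
| flask | 40.0 mM | 80.0 mM |  | 10 min |

Monday's run (percent of the substrate charged)

| time / s | open intermediate / % | target / % |
|---|---|---|
| 15.0 | 12 | 0 |
| 30.0 | 12 | 2 |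
| 60.0 | 15 | 4 |
| 120 | 14 | 5 |

Sunday's run (percent of the substrate charged)

| time / min | open intermediate / % | target / % |
|---|---|---|
| 0.250 | 13 | 1 |
| 0.833 | 24 | 6 |
| 3.00 | 13 | 13 |
| 10.0 | 2 | 5 |

(standard deviation of a reading: 1.5 percentage points)

- the moment within 10 min at which there is most open intermediate
- the amount of open intermediate, in percent of the substrate charged, at that time

My own reckoning assumes that each partner quickly takes one reagent. Charged reagent minus charged partner is then 40.0 mM on Monday and 80.0 mM on Sunday; call it the spare reagent. Sunday's later climb of open intermediate plus target is 2.94 times Monday's, more than the charged ratio of 1.50, which fits that assumption. Monday's spare reagent equals its substrate, so the rate then falls as the square of the fraction left: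

rate from the first reading, taken as already after the partner's uptake: 0.480 min⁻¹
time constant of that falling rate: 2.08 min
substrate left at the end: 17.2%, rate slowed 33.6 times

Monday's readings of open intermediate stand at 15% at 60.0 s and 14% at 120 s, with a scatter of 1.5 percentage points, so I read a top of about 14.5% near 60.0 s.

The forecast gives 15% at 1.5 min: “Sunday's peak near 1 min therefore moves to about 1.5 min”.

The flask gives 15.2% at 0.983 min.

    reagent + partner → second intermediate (k = 2.60 L mol⁻¹ s⁻¹)
    open intermediate → side product (k = 0.0160 s⁻¹)
    substrate + reagent → open intermediate (k = 0.160 L mol⁻¹ s⁻¹)
    open intermediate + second intermediate ⇌ target (K = 34.0 L mol⁻¹, k = 0.150 L mol⁻¹ s⁻¹)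

At 10.0 min this flask holds 8.18 mM of substrate, 20.5% of its charge, and 8.18 mM of reagent, with partner at 0%. With 140 mM of reagent, the spare reagent is 100 mM, which exceeds the substrate and should leave 42.9% of the reagent charge. That flask peaks at 28.9% of open intermediate and ends with 0.19% of its substrate and 43% of its reagent.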